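**Plan**
Numbering (daucane): C1 = CH3-bearing ring-fusion carbon, C2/C3 = ring CH2, C4 = C(OH)(iPr), C5 = ring-fusion CH, C6 = CH–O-aroyl, C7 = CH2, C8(CH3)=C9, C10 = CH–O-isovaleryl; β = face of the C1 methyl, α = the other face.
Retrosynthetic cuts, in order: both ester C–O bonds; C6–H; C5–H and C4–O (α,β-epoxy ketone, from an enone); C2–C3 and C4–C5 of the five-membered ring ((3+2) of a cyclopropyl ketone with 3-methylbut-1-yne); C8=C9 (metathesis); C6–C7; the cyclopropane CH2; C1–CH3; C10–alkyne.
Forward: C10 carbinol → Z-trisubstituted alkene → cyclopropane → seven-membered ring → five-membered ring (key step) → C4, C5, C6 → two esters.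
Stereochemistry: C10 from catalytic asymmetric alkynylation; C1 from ligand-controlled cyclopropanation; C4 from C10-hydroxyl-directed epoxidation; C5 from kinetic protonation of a regiodefined samarium enolate (the annulation itself can only give the cis ring fusion); C6 from hydroxyl-directed reduction.
Enabling feature: in bicyclo[5.1.0]octenone 11 the C6 carbonyl sits on cyclopropane carbon C5 (cyclopropane C1–C2–C5 fused to the seven-membered ring), so its ketyl opens the exocyclic C5–C2 bond to a C2 radical and a C5 enolate, the two sites that alkyne carbons C3 and C4 join.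

Key step: step 10

Remark: 1, 2, 12 and all reagents (both enantiomers of ProPhenol and of the dioxaborolane ligand included) are taken as commercial; in step 1 the ProPhenol enantiomer is the one that gives the 4R carbinol.

Step 1
Reactants: 1 acrolein; 2 methyl propiolate
Product: 3 methyl (4R)-4-hydroxyhex-5-en-2-ynoate
Conditions: Me2Zn (3 equiv), ProPhenol (10 mol %), Ph3PO (20 mol %), toluene, 4 °C; aq NH4Cl
Reagents that add atoms: none
Why: Catalytic asymmetric alkynylation (1,2-addition of the zinc alkynylide to the enal under ProPhenol–zinc catalysis) should give the propargylic alcohol, the chiral dinuclear zinc complex choosing the aldehyde face and so setting C10 as R.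

Step 2
Reactants: 3 methyl (4R)-4-hydroxyhex-5-en-2-ynoate
Product: 4 methyl (4R)-4-[(tert-butyldimethylsilyl)oxy]hex-5-en-2-ynoate
Conditions: TBSCl, imidazole, DMF, 0 °C to rt
Reagents that add atoms: tert-butyldimethylsilyl chloride, CC(C)(C)[Si](C)(C)Cl
Why: Standard silyl ether formation protects the C10 hydroxyl from the cuprate, hydride, carbenoid, Grignard and oxidation steps that follow and does not touch the stereocentre.

Step 3
Reactants: 4 methyl (4R)-4-[(tert-butyldimethylsilyl)oxy]hex-5-en-2-ynoate
Product: 5 methyl (2Z,4R)-4-[(tert-butyldimethylsilyl)oxy]-3-methylhexa-2,5-dienoate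
Conditions: Me2CuLi (from MeLi and CuI, 1.3 equiv), THF, −78 °C; MeOH then aq NH4Cl at −78 °C
Reagents that add atoms: lithium dimethylcuprate, [Li+].C[Cu-]C
Why: Conjugate syn-carbocupration of the ynoate followed by protonation of the vinylcuprate at −78 °C places CH3 and H cis, so the ester carbon (C6) and C10 end up cis on the new trisubstituted alkene (Z), as a cis-fused cyclopropane later requires.

Step 4
Reactants: 5 methyl (2Z,4R)-4-[(tert-butyldimethylsilyl)oxy]-3-methylhexa-2,5-dienoate
Product: 6 (2Z,4R)-4-[(tert-butyldimethylsilyl)oxy]-3-methylhexa-2,5-dien-1-ol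
Conditions: i-Bu2AlH (2.3 equiv), CH2Cl2, −78 °C; aq potassium sodium tartrate
Reagents that add atoms: none
Why: 1,2-Reduction of the enoate with i-Bu2AlH should give the allylic alcohol with the alkene geometry unchanged.

Step 5
Reactants: 6 (2Z,4R)-4-[(tert-butyldimethylsilyl)oxy]-3-methylhexa-2,5-dien-1-ol
Product: 7 [(1R,2S)-2-{(1R)-1-[(tert-butyldimethylsilyl)oxy]prop-2-en-1-yl}-2-methylcyclopropyl]methanol
Conditions: Zn(CH2I)2·DME (from Et2Zn, CH2I2, DME; 2.2 equiv), (4S,5S)-2-butyl-N,N,N',N'-tetramethyl-1,3,2-dioxaborolane-4,5-dicarboxamide (1.2 equiv; the enantiomer that delivers CH2 anti to the silyloxy group), CH2Cl2, −10 °C to rt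
Reagents that add atoms: diiodomethane (delivered as Zn(CH2I)2), ICI
Why: Charette asymmetric Simmons–Smith cyclopropanation: the zinc alkoxide of the primary allylic alcohol, bound to the chiral dioxaborolane, receives CH2 on the alkene face chosen by the ligand (also the face anti to the bulky C10 silyloxy group in the A(1,3)-minimised conformer), which sets C1 and C5 stereospecifically from the Z alkene, places the CH2 cis to the C10 oxygen in the later ring, and leaves the vinyl group untouched.

Step 6
Reactants: 7 [(1R,2S)-2-{(1R)-1-[(tert-butyldimethylsilyl)oxy]prop-2-en-1-yl}-2-methylcyclopropyl]methanol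
Product: 8 (1R,2S)-2-{(1R)-1-[(tert-butyldimethylsilyl)oxy]prop-2-en-1-yl}-2-methylcyclopropane-1-carbaldehyde
Conditions: Dess–Martin periodinane, NaHCO3, CH2Cl2, 0 °C to rt
Reagents that add atoms: none
Why: Dess–Martin oxidation under buffered neutral conditions should give the aldehyde without epimerising the cyclopropane carbon or cleaving the silyl ether.

Step 7
Reactants: 8 (1R,2S)-2-{(1R)-1-[(tert-butyldimethylsilyl)oxy]prop-2-en-1-yl}-2-methylcyclopropane-1-carbaldehyde
Product: 9 1-[(1R,2S)-2-{(1R)-1-[(tert-butyldimethylsilyl)oxy]prop-2-en-1-yl}-2-methylcyclopropyl]-3-methylbut-3-en-1-ol (both carbinol epimers)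
Conditions: 2-methylallylmagnesium chloride, THF, −78 °C; aq NH4Cl
Reagents that add atoms: 2-methylallylmagnesium chloride, CC(=C)C[Mg]Cl
Why: Grignard 1,2-addition of the 2-methylallyl nucleophile to the aldehyde forms the C6–C7 bond, and the new carbinol centre is removed in step 8, so its configuration does not matter.

Step 8
Reactants: 9 1-[(1R,2S)-2-{(1R)-1-[(tert-butyldimethylsilyl)oxy]prop-2-en-1-yl}-2-methylcyclopropyl]-3-methylbut-3-en-1-ol
Product: 10 1-[(1R,2S)-2-{(1R)-1-[(tert-butyldimethylsilyl)oxy]prop-2-en-1-yl}-2-methylcyclopropyl]-3-methylbut-3-en-1-one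
Conditions: Dess–Martin periodinane, NaHCO3, CH2Cl2, 0 °C
Reagents that add atoms: none
Why: Dess–Martin oxidation of the secondary alcohol gives the cyclopropyl ketone under non-basic conditions that keep the β,γ-alkene out of conjugation.

Step 9
Reactants: 10 1-[(1R,2S)-2-{(1R)-1-[(tert-butyldimethylsilyl)oxy]prop-2-en-1-yl}-2-methylcyclopropyl]-3-methylbut-3-en-1-one
Product: 11 (1R,6R,7S)-6-[(tert-butyldimethylsilyl)oxy]-4,7-dimethylbicyclo[5.1.0]oct-4-en-2-one
Conditions: second-generation Grubbs catalyst (5 mol %), CH2Cl2 (2 mM), 40 °C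
Reagents that add atoms: none
Why: Ring-closing metathesis between the 1,1-disubstituted and the monosubstituted alkene, held close by the cis-cyclopropane, should close the seven-membered ring and place the trisubstituted C8=C9 alkene unambiguously, with loss of ethene.

Step 10
Reactants: 11 (1R,6R,7S)-6-[(tert-butyldimethylsilyl)oxy]-4,7-dimethylbicyclo[5.1.0]oct-4-en-2-one; 12 3-methylbut-1-yne
Product: 13 10α-[(tert-butyldimethylsilyl)oxy]-5β-dauca-3,8-dien-6-one (cis-fused, H5 syn to the C1 methyl)
Conditions: SmI2 (20 mol %), Sm metal (20 mol %), 12 (5 equiv), THF, 55 °C, sealed tube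
Reagents that add atoms: none
Why: Single-electron transfer from SmI2 to the C6 carbonyl gives a ketyl whose exocyclic cyclopropane bond C5–C2 opens to a primary C2 radical and a trivalent-samarium enolate at C5–C6; the radical adds to the terminal carbon of 12 (C2–C3 bond), the resulting vinyl radical closes onto the enolate carbon (C4–C5 bond), and the new ketyl returns its electron to samarium, so SmI2 turns over. The closest known reaction type is the SmI2-catalysed radical-relay formal (3+2) cycloaddition of alkyl cyclopropyl ketones with alkynes, to which fused bicyclic ketones are amenable. The five-membered ring closes by 5-exo-trig attack of the C4 vinyl radical on C5 of the enolate, the first bond having been made intermolecularly. The only new stereocentre, C5, is fixed by the tether: C2 sits on the α face of the seven-membered ring at C1, so C4 must bond to the same face of C5 (cis fusion), and this centre is deliberately reset in steps 12 and 14. The step needs cleavage of C5–C2 rather than C5–C1 and addition to the CH terminus of the alkyne: the first should be secured by the better overlap of the exocyclic bond with the ketyl orbital in the rigid bicycle and by faster trapping of the unhindered primary radical, the second by the steric and radical-stability bias of a terminal alkyne, while the unactivated C8=C9 alkene offers no feasible ring closure.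

Step 11
Reactants: 13 10α-[(tert-butyldimethylsilyl)oxy]-5β-dauca-3,8-dien-6-one
Product: 14 10α-hydroxy-5β-dauca-3,8-dien-6-one
Conditions: HF·pyridine, pyridine, THF, 0 °C to rt
Reagents that add atoms: none
Why: Fluoride-mediated cleavage of the silyl ether under non-basic, buffered conditions frees the C10 hydroxyl needed as the directing group in step 12 without moving either β,γ-alkene.

Step 12
Reactants: 14 10α-hydroxy-5β-dauca-3,8-dien-6-one
Product: 16 4α,5α-epoxy-10α-hydroxydauc-8-en-6-one, via conjugated hydroxy enone 15 (not isolated)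
Conditions: DBU (1.5 equiv), t-BuOOH (5.5 M in decane, 3 equiv), CH2Cl2, 0 °C
Reagents that add atoms: tert-butyl hydroperoxide, CC(C)(C)OO
Why: DBU first moves the C3=C4 alkene into conjugation through the doubly activated C5–H (which erases the cis-fused centre), and the tetrasubstituted enone then undergoes Weitz–Scheffer nucleophilic epoxidation in which the C10 hydroxyl, lying under the α face of the five-membered ring (gauche to C2 and C5), hydrogen-bonds the tert-butylperoxide and delivers it to C4 from that face, so the C4–O bond is set anti to the C1 methyl while the electron-rich C8=C9 alkene is left alone.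

Step 13
Reactants: 16 4α,5α-epoxy-10α-hydroxydauc-8-en-6-one
Product: 17 4α,5α-epoxy-6-oxodauc-8-en-10α-yl 3-methylbutanoate
Conditions: 3-methylbutanoyl chloride, pyridine, DMAP (10 mol %), CH2Cl2, 0 °C to rt
Reagents that add atoms: 3-methylbutanoyl chloride, CC(C)CC(Cl)=O
Why: DMAP-catalysed acylation of the only hydroxyl installs the C10 isovalerate now, before the base-sensitive ketol is formed.

Step 14
Reactants: 17 4α,5α-epoxy-6-oxodauc-8-en-10α-yl 3-methylbutanoate
Product: 18 4α-hydroxy-6-oxo-5α-dauc-8-en-10α-yl 3-methylbutanoate (trans-fused)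
Conditions: SmI2 (2.5 equiv), THF/MeOH, −78 °C, 10 min; pH 7 phosphate buffer at −78 °C
Reagents that add atoms: none
Why: SmI2 reduction of the α,β-epoxy ketone cleaves the C5–O bond by two single-electron transfers and leaves C4–O untouched, and the regiodefined samarium enolate is protonated at C5 by samarium-bound methanol from the α face (the face of the C4 alkoxide, the β face being screened by the C1 methyl and the C4 isopropyl), which should give the trans ring fusion under kinetic control.

Step 15
Reactants: 18 4α-hydroxy-6-oxo-5α-dauc-8-en-10α-yl 3-methylbutanoate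
Product: 19 4α,6β-dihydroxy-5α-dauc-8-en-10α-yl 3-methylbutanoate
Conditions: Me4NBH(OAc)3 (5 equiv), MeCN/AcOH (1:1), −30 °C
Reagents that add atoms: none
Why: Evans–Saksena hydroxyl-directed reduction, in which the C4 hydroxyl binds the acetoxyborohydride and delivers hydride to the α face of the C6 ketone (also the less hindered face), should give the 1,3-anti diol with the C6 hydroxyl β in an acidic medium that does not epimerise C5.

Step 16
Reactants: 19 4α,6β-dihydroxy-5α-dauc-8-en-10α-yl 3-methylbutanoate
Product: 20 4α-hydroxy-10α-(3-methylbutanoyloxy)-5α-dauc-8-en-6β-yl 4-acetoxybenzoate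
Conditions: 4-acetoxybenzoyl chloride (2 equiv), DMAP, Et3N, CH2Cl2, 0 °C to rt
Reagents that add atoms: 4-acetoxybenzoyl chloride, CC(=O)Oc1ccc(cc1)C(Cl)=O
Why: DMAP-catalysed acylation with the acid chloride should esterify the only secondary hydroxyl, the tertiary C4 hydroxyl being too hindered to react.

Step 17
Reactants: 20 4α-hydroxy-10α-(3-methylbutanoyloxy)-5α-dauc-8-en-6β-yl 4-acetoxybenzoate
Product: 21 4α-hydroxy-10α-(3-methylbutanoyloxy)-5α-dauc-8-en-6β-yl 4-hydroxybenzoate (the target)
Conditions: pyrrolidine (3 equiv), CH2Cl2, 0 °C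
Reagents that add atoms: none
Why: Chemoselective aminolysis of the aryl acetate, which is far more electrophilic than the two alkyl esters, frees the phenol and gives the target.

**Compound list**
1 | acrolein (prop-2-enal) | C=CC=O | starting material
2 | methyl propiolate (methyl prop-2-ynoate) | COC(=O)C#C | starting material
3 | methyl (4R)-4-hydroxyhex-5-en-2-ynoate | COC(=O)C#C[C@H](O)C=C | intermediate
4 | methyl (4R)-4-[(tert-butyldimethylsilyl)oxy]hex-5-en-2-ynoate | COC(=O)C#C[C@H](O[Si](C)(C)C(C)(C)C)C=C | intermediate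
5 | methyl (2Z,4R)-4-[(tert-butyldimethylsilyl)oxy]-3-methylhexa-2,5-dienoate | COC(=O)/C=C(/C)[C@H](O[Si](C)(C)C(C)(C)C)C=C | intermediate
6 | (2Z,4R)-4-[(tert-butyldimethylsilyl)oxy]-3-methylhexa-2,5-dien-1-ol | OC/C=C(/C)[C@H](O[Si](C)(C)C(C)(C)C)C=C | intermediate
7 | [(1R,2S)-2-{(1R)-1-[(tert-butyldimethylsilyl)oxy]prop-2-en-1-yl}-2-methylcyclopropyl]methanol | OC[C@@H]1C[C@]1(C)[C@H](O[Si](C)(C)C(C)(C)C)C=C | intermediate
8 | (1R,2S)-2-{(1R)-1-[(tert-butyldimethylsilyl)oxy]prop-2-en-1-yl}-2-methylcyclopropane-1-carbaldehyde | O=C[C@@H]1C[C@]1(C)[C@H](O[Si](C)(C)C(C)(C)C)C=C | intermediate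
9 | 1-[(1R,2S)-2-{(1R)-1-[(tert-butyldimethylsilyl)oxy]prop-2-en-1-yl}-2-methylcyclopropyl]-3-methylbut-3-en-1-ol (carbinol centre as both epimers) | C=C(C)CC(O)[C@@H]1C[C@]1(C)[C@H](O[Si](C)(C)C(C)(C)C)C=C | intermediate
10 | 1-[(1R,2S)-2-{(1R)-1-[(tert-butyldimethylsilyl)oxy]prop-2-en-1-yl}-2-methylcyclopropyl]-3-methylbut-3-en-1-one | C=C(C)CC(=O)[C@@H]1C[C@]1(C)[C@H](O[Si](C)(C)C(C)(C)C)C=C | intermediate
11 | (1R,6R,7S)-6-[(tert-butyldimethylsilyl)oxy]-4,7-dimethylbicyclo[5.1.0]oct-4-en-2-one | CC1=C[C@@H](O[Si](C)(C)C(C)(C)C)[C@@]2(C)C[C@H]2C(=O)C1 | intermediate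
12 | 3-methylbut-1-yne | CC(C)C#C | starting material
13 | 10α-[(tert-butyldimethylsilyl)oxy]-5β-dauca-3,8-dien-6-one (cis-fused) | CC1=C[C@@H](O[Si](C)(C)C(C)(C)C)[C@@]2(C)CC=C(C(C)C)[C@H]2C(=O)C1 | intermediate
14 | 10α-hydroxy-5β-dauca-3,8-dien-6-one | CC1=C[C@@H](O)[C@@]2(C)CC=C(C(C)C)[C@H]2C(=O)C1 | intermediate
15 | 10α-hydroxydauca-4,8-dien-6-one | CC1=C[C@@H](O)[C@@]2(C)CCC(C(C)C)=C2C(=O)C1 | intermediate (not isolated)
16 | 4α,5α-epoxy-10α-hydroxydauc-8-en-6-one | CC1=C[C@@H](O)[C@@]2(C)CC[C@@]3(C(C)C)O[C@@]23C(=O)C1 | intermediate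
17 | 4α,5α-epoxy-6-oxodauc-8-en-10α-yl 3-methylbutanoate | CC1=C[C@@H](OC(=O)CC(C)C)[C@@]2(C)CC[C@@]3(C(C)C)O[C@@]23C(=O)C1 | intermediate
18 | 4α-hydroxy-6-oxo-5α-dauc-8-en-10α-yl 3-methylbutanoate (trans-fused) | CC1=C[C@@H](OC(=O)CC(C)C)[C@@]2(C)CC[C@](O)(C(C)C)[C@@H]2C(=O)C1 | intermediate
19 | 4α,6β-dihydroxy-5α-dauc-8-en-10α-yl 3-methylbutanoate | CC1=C[C@@H](OC(=O)CC(C)C)[C@@]2(C)CC[C@](O)(C(C)C)[C@@H]2[C@H](O)C1 | intermediate
20 | 4α-hydroxy-10α-(3-methylbutanoyloxy)-5α-dauc-8-en-6β-yl 4-acetoxybenzoate | CC1=C[C@@H](OC(=O)CC(C)C)[C@@]2(C)CC[C@](O)(C(C)C)[C@@H]2[C@H](OC(=O)c2ccc(OC(C)=O)cc2)C1 | intermediate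
21 | (1S,4S,5S,6R,10R)-4-hydroxy-10-(3-methylbutanoyloxy)dauc-8-en-6-yl 4-hydroxybenzoate (daucane numbering) | CC1=C[C@@H](OC(=O)CC(C)C)[C@@]2(C)CC[C@](O)(C(C)C)[C@@H]2[C@H](OC(=O)c2ccc(O)cc2)C1 | target

Total step count: 17. Longest linear sequence: 17 steps (steps 1 to 17; 12 enters as a commercial reactant).

**Three steps most likely to fail**

1. Step 10. The primary C2 radical may be captured too slowly by an unactivated terminal alkyne, so that re-closure of the cyclopropane, opening of the other cyclopropane bond (C5–C1) or loss of the divalent samarium catalyst takes over. The fallback sets out from 11 and comes back at 16, and swaps the alkyne for a polarity-matched radical acceptor. Markovnikov hydrothiolation of 12 with thiophenol (Pd(OAc)2 cat., THF, 40 °C) should give phenyl(3-methylbut-1-en-2-yl)sulfane F1, and oxidation with mCPBA the vinyl sulfone F2. The same SmI2/Sm metal conditions with 11 and F2 should then give the β-sulfonyl ketone F3, because the nucleophilic primary radical adds fast to the electron-poor alkene and the electrophilic α-sulfonyl radical closes on the electron-rich enolate. HF·pyridine would give the hydroxy sulfone F4. DBU/t-BuOOH would then eliminate benzenesulfinate (E1cB) to 15 in the flask and epoxidise it as in step 12 to 16.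

2. Step 12. Prolonged exposure of the β,γ-unsaturated ketone to base while the hindered tetrasubstituted enone is slowly epoxidised may move the C8=C9 alkene into conjugation, and hydroxyl-directed delivery of the peroxide may not fully control the face. The fallback sets out from 13 and comes back at 16, and brings the oxygen in from a C6 carbinol under neutral conditions. Brief treatment of 13 with catalytic DBU alone should give the silyl enone F5. Corey–Bakshi–Shibata reduction (oxazaborolidine enantiomer chosen to deliver hydride to the β face, BH3·SMe2) should give the 6α-carbinol F6 under reagent control. VO(acac)2/t-BuOOH epoxidation directed by that carbinol (syn to the hydroxyl, hence α) would give the epoxy alcohol F7, Dess–Martin oxidation the silyl epoxy ketone F8, and HF·pyridine 16.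

3. Step 14. The samarium enolate may be protonated on the wrong face, or the kinetically formed trans-fused ketol may equilibrate (C5 epimerisation, retro-aldol) in the methoxide-containing medium before the quench. The fallback sets out from 17 and comes back at 18, and replaces enolate protonation by a radical hydrogen-atom transfer. Cp2TiCl (from Cp2TiCl2 and Zn dust) with 1,4-cyclohexadiene in THF should open the epoxide homolytically at C5–O through trivalent titanium, and the C5 α-keto radical should take a hydrogen atom on the open α face under neutral, aprotic conditions. No new compound is made.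

**Further compounds**
F1 | step 10 | phenyl(3-methylbut-1-en-2-yl)sulfane | CC(C)C(=C)Sc1ccccc1
F2 | step 10 | [(3-methylbut-1-en-2-yl)sulfonyl]benzene | CC(C)C(=C)S(=O)(=O)c1ccccc1
F3 | step 10 | 10α-[(tert-butyldimethylsilyl)oxy]-4-(phenylsulfonyl)-5β-dauc-8-en-6-one (C4 epimers) | CC1=C[C@@H](O[Si](C)(C)C(C)(C)C)[C@@]2(C)CCC(C(C)C)(S(=O)(=O)c3ccccc3)[C@H]2C(=O)C1
F4 | step 10 | 10α-hydroxy-4-(phenylsulfonyl)-5β-dauc-8-en-6-one (C4 epimers) | CC1=C[C@@H](O)[C@@]2(C)CCC(C(C)C)(S(=O)(=O)c3ccccc3)[C@H]2C(=O)C1
F5 | step 12 | 10α-[(tert-butyldimethylsilyl)oxy]dauca-4,8-dien-6-one | CC1=C[C@@H](O[Si](C)(C)C(C)(C)C)[C@@]2(C)CCC(C(C)C)=C2C(=O)C1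
F6 | step 12 | 10α-[(tert-butyldimethylsilyl)oxy]dauca-4,8-dien-6α-ol | CC1=C[C@@H](O[Si](C)(C)C(C)(C)C)[C@@]2(C)CCC(C(C)C)=C2[C@@H](O)C1
F7 | step 12 | 4α,5α-epoxy-10α-[(tert-butyldimethylsilyl)oxy]dauc-8-en-6α-ol | CC1=C[C@@H](O[Si](C)(C)C(C)(C)C)[C@@]2(C)CC[C@@]3(C(C)C)O[C@@]23[C@@H](O)C1
F8 | step 12 | 4α,5α-epoxy-10α-[(tert-butyldimethylsilyl)oxy]dauc-8-en-6-one | CC1=C[C@@H](O[Si](C)(C)C(C)(C)C)[C@@]2(C)CC[C@@]3(C(C)C)O[C@@]23C(=O)C1
F0 | step 14 | none | none
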